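**Retrosynthetic overview**
- The strategy rests on ring A: a benzo ring fused to the dihydrofuran through C3a–C7a, with oxygen at C7a (O1) and C4, hydrogen at C5 and C7, and the arylethyl chain at C6. It is cut into three alkynes: C7≡C7a (an ethynyl ether on O1), C3a≡C4 (a silyl ynol ether on C3) and C5≡C6 (4-(4-methoxyphenyl)but-1-yne).
- The first two alkynes are tied by O1–C2–C3, so one rhodium-catalysed (2+2+2) cycloaddition forms C3a–C7a, C4–C5 and C6–C7 and closes the dihydrofuran ring and ring A in the same event. Rings B, C and D are bought as methyl ethers.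
- The anti C2/C3 pair is set before any ring exists, by chirality transfer from an enantioenriched 1-aryl propargylic mesylate through an allenylzinc addition to 2,4-dimethoxybenzaldehyde.
- The carbinol is carried as a dichlorovinyl ether (latent ethynyl ether) while the C3 alkyne is oxidised to the silyl ynol ether. Fluoride and BBr3 then free the six phenols (one silyl ether, five methyl ethers).

Key step: step 8

Assumption: the ProPhenol enantiomer written in step 1 is taken to give the R carbinol; if its sense of induction is the opposite, the other ligand enantiomer is used and nothing else changes.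

**Step 1**
Reactants: 1 3,5-dimethoxybenzaldehyde; 2 (triethylsilyl)acetylene
Product: 3 (R)-1-(3,5-dimethoxyphenyl)-3-(triethylsilyl)prop-2-yn-1-ol
Conditions: Me2Zn (3 equiv), (S,S)-ProPhenol (10 mol %), Ph3PO (20 mol %), toluene, 0 °C
Reagents that add atoms: none
Why: Zinc–ProPhenol catalysed enantioselective alkynylation of an aromatic aldehyde, in which the dinuclear zinc catalyst delivers the zinc acetylide to one face of the aldehyde and so sets the carbinol centre as R.

**Step 2**
Reactants: 3 (R)-1-(3,5-dimethoxyphenyl)-3-(triethylsilyl)prop-2-yn-1-ol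
Product: 4 (R)-1-(3,5-dimethoxyphenyl)-3-(triethylsilyl)prop-2-yn-1-yl methanesulfonate
Conditions: Ms2O, Et3N, CH2Cl2, −40 °C; used crude at once
Reagents that add atoms: methanesulfonic anhydride CS(=O)(=O)OS(C)(=O)=O
Why: O-Sulfonylation of the propargylic alcohol does not touch the C–O bond, and the anhydride avoids chloride that could displace the benzylic mesylate, so the configuration is retained.

**Step 3**
Reactants: 4 (R)-1-(3,5-dimethoxyphenyl)-3-(triethylsilyl)prop-2-yn-1-yl methanesulfonate; 5 2,4-dimethoxybenzaldehyde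
Product: 7 (1S,2S)-1-(2,4-dimethoxyphenyl)-2-(3,5-dimethoxyphenyl)-4-(triethylsilyl)but-3-yn-1-ol (anti alcohol), via allenylzinc mesylate 6 (not isolated)
Conditions: Pd(OAc)2 (5 mol %), PPh3 (5 mol %), Et2Zn (3 equiv), THF, −78 to −20 °C; aqueous work-up
Reagents that add atoms: none
Why: Marshall propargylation: zerovalent palladium formed in the flask displaces the mesylate in the anti SN2' sense, transmetallation gives the P-configured allenylzinc 6, and its cyclic SE2' addition to 5 forms the new C–C bond on the face opposite to the departed mesylate (propargylic centre S by net inversion) with the aldehyde aryl group turned away from the 3,5-dimethoxyphenyl group in the chair-like transition state (anti, carbinol centre S).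

**Step 4**
Reactants: 7 (1S,2S)-1-(2,4-dimethoxyphenyl)-2-(3,5-dimethoxyphenyl)-4-(triethylsilyl)but-3-yn-1-ol
Product: 9 triethyl{(3S,4S)-4-[(E)-1,2-dichloroethenoxy]-4-(2,4-dimethoxyphenyl)-3-(3,5-dimethoxyphenyl)but-1-yn-1-yl}silane, via potassium alkoxide 8 (not isolated)
Conditions: KH, THF, 0 °C (10 min); Cl2C=CHCl (1.1 equiv), −50 °C to rt
Reagents that add atoms: trichloroethylene ClC=C(Cl)Cl
Why: Dichlorovinylation of an alkoxide: 8 adds in the anti sense to dichloroacetylene generated in the flask from trichloroethylene and protonation gives the E-1,2-dichlorovinyl ether without touching either stereocentre, the triethylsilyl cap (chosen over trimethylsilyl) keeping the alkyne terminus inert to the alkoxide and the cold, short alkoxide lifetime guarding against retro-propargylation.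

**Step 5**
Reactants: 9 triethyl{(3S,4S)-4-[(E)-1,2-dichloroethenoxy]-4-(2,4-dimethoxyphenyl)-3-(3,5-dimethoxyphenyl)but-1-yn-1-yl}silane
Product: 10 (3R,4S)-4-[(E)-1,2-dichloroethenoxy]-4-(2,4-dimethoxyphenyl)-3-(3,5-dimethoxyphenyl)but-1-yne (same spatial arrangement; the C3 descriptor changes only by priority)
Conditions: K2CO3 (0.3 equiv), MeOH–THF, rt
Reagents that add atoms: none
Why: Base-catalysed methanolysis of the C(sp)–Si bond; the dichlorovinyl ether is inert to carbonate in methanol and the medium is too weakly basic to isomerise the benzylic propargylic C–H to an allene.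

**Step 6**
Reactants: 10 (3R,4S)-4-[(E)-1,2-dichloroethenoxy]-4-(2,4-dimethoxyphenyl)-3-(3,5-dimethoxyphenyl)but-1-yne
Product: 13 {[(3S,4S)-4-[(E)-1,2-dichloroethenoxy]-4-(2,4-dimethoxyphenyl)-3-(3,5-dimethoxyphenyl)but-1-yn-1-yl]oxy}triisopropylsilane, via lithium acetylide 11 (not isolated), via lithium ynolate 12 (not isolated)
Conditions: LiN(SiMe3)2 (1.05 equiv), THF, −78 °C; t-BuOOLi (from t-BuOOH and LiN(SiMe3)2), −78 to 0 °C; iPr3SiOTf, −78 °C
Reagents that add atoms: lithium tert-butyl peroxide CC(C)(C)OO[Li]; triisopropylsilyl trifluoromethanesulfonate CC(C)[Si](OS(=O)(=O)C(F)(F)F)(C(C)C)C(C)C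
Why: Oxidation of a lithium acetylide by lithium tert-butyl peroxide to the ynolate, then O-silylation (the established siloxyalkyne preparation); one equivalent of amide base removes only the acetylenic proton and leaves the dichlorovinyl ether alone.

**Step 7**
Reactants: 13 {[(3S,4S)-4-[(E)-1,2-dichloroethenoxy]-4-(2,4-dimethoxyphenyl)-3-(3,5-dimethoxyphenyl)but-1-yn-1-yl]oxy}triisopropylsilane
Product: 16 {[(3S,4S)-4-(2,4-dimethoxyphenyl)-3-(3,5-dimethoxyphenyl)-4-(ethynyloxy)but-1-yn-1-yl]oxy}triisopropylsilane (anti diyne), via chloroethynyl ether 14 (not isolated), via lithium alkoxyacetylide 15 (not isolated)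
Conditions: n-BuLi (2.1 equiv), Et2O, −78 to −50 °C; MeOH, −78 °C; cold filtration through basic alumina, used at once
Reagents that add atoms: none
Why: Dichlorovinyl ether route to terminal ynol ethers: butyllithium eliminates HCl to 14, chlorine–lithium exchange gives 15 and cold protonation frees the ethynyl ether, while at −78 °C the hindered triisopropylsilyl group is expected to resist attack at silicon.

**Step 8**
Reactants: 16 {[(3S,4S)-4-(2,4-dimethoxyphenyl)-3-(3,5-dimethoxyphenyl)-4-(ethynyloxy)but-1-yn-1-yl]oxy}triisopropylsilane; 17 4-(4-methoxyphenyl)but-1-yne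
Product: 18 {[(2S,3S)-2-(2,4-dimethoxyphenyl)-3-(3,5-dimethoxyphenyl)-6-[2-(4-methoxyphenyl)ethyl]-2,3-dihydro-1-benzofuran-4-yl]oxy}triisopropylsilane (trans; the 4-O-silyl pentamethyl ether of the target)
Conditions: [Rh(cod)2]BF4 (10 mol %), rac-BINAP (10 mol %), H2 then Ar, CH2Cl2, rt; 17 (4 equiv); 16 added by syringe pump
Reagents that add atoms: none
Why: Proposed new method: the BINAP-ligated rhodium cation (monovalent) binds both ynol ether triple bonds of 16 and joins them by oxidative cyclisation to a trivalent rhodacyclopentadiene, a polarity-matched union of the nucleophilic β-carbon of the silyl ynol ether (C3a) with the oxygen-bearing carbon of the ethynyl ether (C7a), after which 17 inserts and reductive elimination releases the arene; the closest known reaction type is the rhodium- or ruthenium-catalysed (2+2+2) cycloaddition of 1,6-diynes with terminal alkynes, which includes ynamide-tethered diynes that give indolines and alkynyl ethers as the monoalkyne, but not a diyne with two ynol ether termini. The dihydrofuran ring closes in the oxidative coupling through the new C3a–C7a bond (five-membered ring from a 1,6-diyne with the three-atom O1–C2–C3 tether), and ring A closes when C6–C7 forms by insertion and C4–C5 by reductive elimination. No stereocentre is created: C2 and C3 sit in the tether, take no part in bond making, and their anti relationship becomes trans in the ring. The step needs crossed rather than homo-coupling and one orientation of insertion: slow addition of 16 to excess 17 favours the crossed product, and the bulky triisopropylsilyloxy group on the C4 terminus should make the unsubstituted CH of 17 bond to C4, so that the chain ends at C6 between two ring hydrogens. Room temperature is required because the secondary benzylic ethynyl ether loses ketene by retro-ene reaction or undergoes sigmatropic shift on heating.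

**Step 9**
Reactants: 18 {[(2S,3S)-2-(2,4-dimethoxyphenyl)-3-(3,5-dimethoxyphenyl)-6-[2-(4-methoxyphenyl)ethyl]-2,3-dihydro-1-benzofuran-4-yl]oxy}triisopropylsilane
Product: 19 (2S,3S)-2-(2,4-dimethoxyphenyl)-3-(3,5-dimethoxyphenyl)-6-[2-(4-methoxyphenyl)ethyl]-2,3-dihydro-1-benzofuran-4-ol
Conditions: Bu4NF, THF, 0 °C
Reagents that add atoms: none
Why: Fluoride desilylation of the aryl silyl ether, which leaves the five methyl ethers and the dihydrobenzofuran untouched.

**Step 10**
Reactants: 19 (2S,3S)-2-(2,4-dimethoxyphenyl)-3-(3,5-dimethoxyphenyl)-6-[2-(4-methoxyphenyl)ethyl]-2,3-dihydro-1-benzofuran-4-ol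
Product: 20 4-[(2S,3S)-3-(3,5-dihydroxyphenyl)-4-hydroxy-6-[2-(4-hydroxyphenyl)ethyl]-2,3-dihydro-1-benzofuran-2-yl]benzene-1,3-diol (CNP0329616.1)
Conditions: BBr3 (excess), CH2Cl2, −78 to 0 °C; then MeOH, H2O
Reagents that add atoms: none
Why: Lewis acid demethylation of the five aryl methyl ethers with BBr3; C3 is not touched, and should the benzylic C2–O bond open transiently the cation can only reclose on one of the two equivalent oxygens of ring A to the more stable trans ring.

**Compound list**
1 | 3,5-dimethoxybenzaldehyde | COc1cc(C=O)cc(OC)c1 | starting material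
2 | (triethylsilyl)acetylene | C#C[Si](CC)(CC)CC | starting material
3 | (R)-1-(3,5-dimethoxyphenyl)-3-(triethylsilyl)prop-2-yn-1-ol | O[C@H](c1cc(OC)cc(OC)c1)C#C[Si](CC)(CC)CC | intermediate
4 | (R)-1-(3,5-dimethoxyphenyl)-3-(triethylsilyl)prop-2-yn-1-yl methanesulfonate | CS(=O)(=O)O[C@H](c1cc(OC)cc(OC)c1)C#C[Si](CC)(CC)CC | intermediate
5 | 2,4-dimethoxybenzaldehyde | COc1ccc(C=O)c(OC)c1 | starting material
6 | (P)-[3-(3,5-dimethoxyphenyl)-1-(triethylsilyl)propa-1,2-dien-1-yl]zinc methanesulfonate | [H]C(c1cc(OC)cc(OC)c1)=[C@]=C([Si](CC)(CC)CC)[Zn]OS(C)(=O)=O | intermediate (not isolated)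
7 | (1S,2S)-1-(2,4-dimethoxyphenyl)-2-(3,5-dimethoxyphenyl)-4-(triethylsilyl)but-3-yn-1-ol (anti) | O[C@H](c1ccc(OC)cc1OC)[C@@H](c1cc(OC)cc(OC)c1)C#C[Si](CC)(CC)CC | intermediate
8 | potassium alkoxide of 7 | [K]O[C@H](c1ccc(OC)cc1OC)[C@@H](c1cc(OC)cc(OC)c1)C#C[Si](CC)(CC)CC | intermediate (not isolated)
9 | triethyl{(3S,4S)-4-[(E)-1,2-dichloroethenoxy]-4-(2,4-dimethoxyphenyl)-3-(3,5-dimethoxyphenyl)but-1-yn-1-yl}silane | Cl/C=C(Cl)\O[C@H](c1ccc(OC)cc1OC)[C@@H](c1cc(OC)cc(OC)c1)C#C[Si](CC)(CC)CC | intermediate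
10 | (3R,4S)-4-[(E)-1,2-dichloroethenoxy]-4-(2,4-dimethoxyphenyl)-3-(3,5-dimethoxyphenyl)but-1-yne | Cl/C=C(Cl)\O[C@H](c1ccc(OC)cc1OC)[C@@H](c1cc(OC)cc(OC)c1)C#C | intermediate
11 | lithium acetylide of 10 | Cl/C=C(Cl)\O[C@H](c1ccc(OC)cc1OC)[C@@H](c1cc(OC)cc(OC)c1)C#C[Li] | intermediate (not isolated)
12 | lithium ynolate from 11 | Cl/C=C(Cl)\O[C@H](c1ccc(OC)cc1OC)[C@@H](c1cc(OC)cc(OC)c1)C#CO[Li] | intermediate (not isolated)
13 | {[(3S,4S)-4-[(E)-1,2-dichloroethenoxy]-4-(2,4-dimethoxyphenyl)-3-(3,5-dimethoxyphenyl)but-1-yn-1-yl]oxy}triisopropylsilane | Cl/C=C(Cl)\O[C@H](c1ccc(OC)cc1OC)[C@@H](c1cc(OC)cc(OC)c1)C#CO[Si](C(C)C)(C(C)C)C(C)C | intermediate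
14 | chloroethynyl ether from 13 | ClC#CO[C@H](c1ccc(OC)cc1OC)[C@@H](c1cc(OC)cc(OC)c1)C#CO[Si](C(C)C)(C(C)C)C(C)C | intermediate (not isolated)
15 | lithium alkoxyacetylide from 14 | [Li]C#CO[C@H](c1ccc(OC)cc1OC)[C@@H](c1cc(OC)cc(OC)c1)C#CO[Si](C(C)C)(C(C)C)C(C)C | intermediate (not isolated)
16 | {[(3S,4S)-4-(2,4-dimethoxyphenyl)-3-(3,5-dimethoxyphenyl)-4-(ethynyloxy)but-1-yn-1-yl]oxy}triisopropylsilane (anti diyne) | C#CO[C@H](c1ccc(OC)cc1OC)[C@@H](c1cc(OC)cc(OC)c1)C#CO[Si](C(C)C)(C(C)C)C(C)C | intermediate
17 | 4-(4-methoxyphenyl)but-1-yne | COc1ccc(CCC#C)cc1 | starting material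
18 | {[(2S,3S)-2-(2,4-dimethoxyphenyl)-3-(3,5-dimethoxyphenyl)-6-[2-(4-methoxyphenyl)ethyl]-2,3-dihydro-1-benzofuran-4-yl]oxy}triisopropylsilane | COc1ccc(CCc2cc(O[Si](C(C)C)(C(C)C)C(C)C)c3c(c2)O[C@H](c2ccc(OC)cc2OC)[C@H]3c2cc(OC)cc(OC)c2)cc1 | intermediate
19 | (2S,3S)-2-(2,4-dimethoxyphenyl)-3-(3,5-dimethoxyphenyl)-6-[2-(4-methoxyphenyl)ethyl]-2,3-dihydro-1-benzofuran-4-ol | COc1ccc(CCc2cc(O)c3c(c2)O[C@H](c2ccc(OC)cc2OC)[C@H]3c2cc(OC)cc(OC)c2)cc1 | intermediate
20 | 4-[(2S,3S)-3-(3,5-dihydroxyphenyl)-4-hydroxy-6-[2-(4-hydroxyphenyl)ethyl]-2,3-dihydro-1-benzofuran-2-yl]benzene-1,3-diol | Oc1ccc(CCc2cc(O)c3c(c2)O[C@H](c2ccc(O)cc2O)[C@H]3c2cc(O)cc(O)c2)cc1 | target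

**Step count**
Total steps: 10. Longest linear sequence: 10 steps (1 to 20); 2, 5 and 17 are bought.

**Steps most likely to fail**

1. Step 8 (key step). The benzylic ethynyl ether may ionise or rearrange at the Lewis-acidic rhodium cation before oxidative coupling, the terminal alkynes may oligomerise, or 17 may insert with the opposite orientation and place the chain at C5.
 - Fallback (known chemistry): it sets out from 7 and 17 and comes back at 19.
 - Methanolysis of the C–Si bond of 7 (K2CO3, MeOH) should give (1S,2R)-1-(2,4-dimethoxyphenyl)-2-(3,5-dimethoxyphenyl)but-3-yn-1-ol F1.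
 - Two equivalents of LiN(SiMe3)2, lithium tert-butyl peroxide and excess iPr3SiOTf would convert F1 in one flask into the O-silyl ether that is also a silyl ynol ether, F2.
 - In parallel, 17 and dichloroketene (Cl3CCOCl, Zn–Cu couple) would give 4,4-dichloro-3-[2-(4-methoxyphenyl)ethyl]cyclobut-2-en-1-one F3, which zinc in acetic acid reduces to 3-[2-(4-methoxyphenyl)ethyl]cyclobut-2-en-1-one F4.
 - Heating F2 with F4 in toluene at 80 °C is a Danheiser benzannulation (4π opening to the vinylketene, (2+2) addition to the siloxyalkyne, 4π opening, 6π closure). It should give 2-[(1S,2S)-2-(2,4-dimethoxyphenyl)-1-(3,5-dimethoxyphenyl)-2-(triisopropylsilyloxy)ethyl]-5-[2-(4-methoxyphenyl)ethyl]-3-(triisopropylsilyloxy)phenol F5, with the C3 side chain between the two ring oxygens and the chain para to it.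
 - Bu4NF would remove both silyl groups to give 2-[(1S,2S)-2-(2,4-dimethoxyphenyl)-1-(3,5-dimethoxyphenyl)-2-hydroxyethyl]-5-[2-(4-methoxyphenyl)ethyl]benzene-1,3-diol F6.
 - Catalytic acid (TsOH, CH2Cl2) ionises the 2,4-dimethoxybenzylic alcohol, and either of the two equivalent phenols of ring A closes the ring trans to the C3 aryl group, giving 19. C3 keeps its configuration and C2 is reset under this control.

2. Step 7. Butyllithium may attack silicon of the silyl ynol ether and expel the ynolate, or deprotonate C3–H and trigger β-elimination; the benzylic ethynyl ether may also decay by acid-catalysed ionisation during isolation.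
 - Fallback: it sets out from 10 and comes back at 16, with the order of events changed so that butyllithium never meets a silyl ynol ether.
 - 10 is taken to the lithium ynolate 12 as in step 6, with exactly one equivalent of peroxide.
 - n-BuLi (2.1 equiv, −78 °C) is then added before any silylating agent. Elimination and chlorine–lithium exchange run on the silicon-free ynolate and should give the dilithium ynolate–alkoxyacetylide F7.
 - One equivalent of tert-butanol protonates the acetylide carbon, the more basic of the two anionic sites, to give the lithium ynolate that carries the free ethynyl ether, F8.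
 - iPr3SiOTf then silylates the ynolate oxygen to give 16, which is filtered cold and used at once.

3. Step 3. Enantiomeric purity may be lost by racemisation of the aryl-substituted mesylate or of the allenylpalladium and allenylzinc species, and facial discrimination may be incomplete with an electron-rich aromatic aldehyde.
 - Fallback: it sets out from 3 and comes back at 7, replacing the configurationally labile zinc reagent by an isolable boron reagent.
 - 3 is converted (ClCO2Me, pyridine) into (R)-1-(3,5-dimethoxyphenyl)-3-(triethylsilyl)prop-2-yn-1-yl methyl carbonate F9.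
 - CuCl/NaOt-Bu/Xantphos-catalysed borylation with B2pin2 displaces the carbonate in the anti SN2' sense and should give the configurationally stable (M)-2-[3-(3,5-dimethoxyphenyl)-1-(triethylsilyl)propa-1,2-dien-1-yl]-4,4,5,5-tetramethyl-1,3,2-dioxaborolane F10. It has the same spatial arrangement as 6.
 - Heating F10 with 5 in toluene adds it through a closed six-membered transition state (anti) and gives 7 after aqueous work-up.

Further compounds
F1 | step 8 | (1S,2R)-1-(2,4-dimethoxyphenyl)-2-(3,5-dimethoxyphenyl)but-3-yn-1-ol | O[C@H](c1ccc(OC)cc1OC)[C@@H](c1cc(OC)cc(OC)c1)C#C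
F2 | step 8 | {[(3S,4S)-4-(2,4-dimethoxyphenyl)-3-(3,5-dimethoxyphenyl)-4-(triisopropylsilyloxy)but-1-yn-1-yl]oxy}triisopropylsilane | CC(C)[Si](C(C)C)(C(C)C)O[C@H](c1ccc(OC)cc1OC)[C@@H](c1cc(OC)cc(OC)c1)C#CO[Si](C(C)C)(C(C)C)C(C)C
F3 | step 8 | 4,4-dichloro-3-[2-(4-methoxyphenyl)ethyl]cyclobut-2-en-1-one | COc1ccc(CCC2=CC(=O)C2(Cl)Cl)cc1
F4 | step 8 | 3-[2-(4-methoxyphenyl)ethyl]cyclobut-2-en-1-one | COc1ccc(CCC2=CC(=O)C2)cc1
F5 | step 8 | 2-[(1S,2S)-2-(2,4-dimethoxyphenyl)-1-(3,5-dimethoxyphenyl)-2-(triisopropylsilyloxy)ethyl]-5-[2-(4-methoxyphenyl)ethyl]-3-(triisopropylsilyloxy)phenol | Oc1cc(CCc2ccc(OC)cc2)cc(O[Si](C(C)C)(C(C)C)C(C)C)c1[C@H](c1cc(OC)cc(OC)c1)[C@H](O[Si](C(C)C)(C(C)C)C(C)C)c1ccc(OC)cc1OC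
F6 | step 8 | 2-[(1S,2S)-2-(2,4-dimethoxyphenyl)-1-(3,5-dimethoxyphenyl)-2-hydroxyethyl]-5-[2-(4-methoxyphenyl)ethyl]benzene-1,3-diol | Oc1cc(CCc2ccc(OC)cc2)cc(O)c1[C@H](c1cc(OC)cc(OC)c1)[C@H](O)c1ccc(OC)cc1OC
F7 | step 7 | dilithium ynolate–alkoxyacetylide from 12 | [Li]C#CO[C@H](c1ccc(OC)cc1OC)[C@@H](c1cc(OC)cc(OC)c1)C#CO[Li]
F8 | step 7 | lithium ynolate bearing the free ethynyl ether | C#CO[C@H](c1ccc(OC)cc1OC)[C@@H](c1cc(OC)cc(OC)c1)C#CO[Li]
F9 | step 3 | (R)-1-(3,5-dimethoxyphenyl)-3-(triethylsilyl)prop-2-yn-1-yl methyl carbonate | COC(=O)O[C@H](c1cc(OC)cc(OC)c1)C#C[Si](CC)(CC)CC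
F10 | step 3 | (M)-2-[3-(3,5-dimethoxyphenyl)-1-(triethylsilyl)propa-1,2-dien-1-yl]-4,4,5,5-tetramethyl-1,3,2-dioxaborolane | [H]C(c1cc(OC)cc(OC)c1)=[C@]=C([Si](CC)(CC)CC)B1OC(C)(C)C(C)(C)O1
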